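## Structural features

Grevirobstol B (C28H40O4) is a 22-membered cyclophane in which two benzene rings are joined twice: by a diaryl ether oxygen from C3 of ring A to C2 of ring B, and by an unbranched chain of sixteen methylene groups from C1 of ring A to C1 of ring B. Ring A is 1,3,5-trisubstituted (chain, ether oxygen, hydroxyl at C5). Ring B is 1,2,3,5-tetrasubstituted, with the chain at C1, the aryloxy group at C2, hydroxyls at C3 and C5, and hydrogen at C4 and C6. There is no stereocentre, so no stereocentres stand next to each other; the alkene geometry and the carbinol centre met on the way are both erased. The fragile groups are the three free phenols: ring B is a 1,2,4-trioxygenated benzene with the C2 and C5 oxygens para, a hydroquinone mono-aryl ether that oxidizes easily, so the hydroxyls are best released last. The real difficulty is twofold. The contiguous chain/aryloxy/hydroxyl array on C1–C3(B) together with the C5 hydroxyl is awkward to reach by substitution on a resorcinol or hydroquinone. The large ring must also be closed at the oxygen on C2(B), which is flanked on both sides, through a flexible C16 tether. The key step exploits the para relation of O–C2 and O–C5 with a third oxygen on C3: this is the pattern formed when a 3-alkoxy-4-oxy-4-(alk-1-en-2-yl)cyclobutenone expands, with C2–C5 coming from the four-membered ring, C1 and C6 from the alkene, and the chain already on the alkene carbon.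

## Logic of the disconnections

27 to 26. The three O–alkyl bonds are cut: methyl on the ring A oxygen, methyl on O–C5(B), isopropyl on O–C3(B). The oxidation-prone phenols are thus carried as ethers until the end, and 26 is a robust, chromatographable macrocycle. The forward step needs one reagent that removes two methyl and one isopropyl group without touching either aryl–oxygen bond of the diaryl ether.

26 to 25. The C3(A)–O bond of the diaryl ether is cut, which opens the 22-membered ring. The oxygen is kept on ring B because the key step delivers it there as the C2 phenol; the ring A carbon becomes the electrophile (a triflate). The gain is an open-chain precursor without ring strain or transannular constraints. The demand is an intramolecular aryl C–O coupling at a di-ortho-substituted phenol that outruns oligomerization and loss of the triflate.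

25 to 24 to 23 to 22. Cut in turn are the S–O bond of the triflate, the two Si–O bonds, and the O–CH3 bond at C5(B). In 22 the three phenolic oxygens stand in three different states: free O–C5, silylated O–C2, silylated ring A oxygen. The methylation therefore needs no selectivity. The forward demand is that triflation of 24 takes the open ring A phenol and leaves the flanked C2(B) phenol.

22 to 19 (key disconnection). The C5(B)–C6(B) bond is cut and C2(B) is reconnected to C5(B), which contracts ring B to a cyclobutenone bearing a 1,1-disubstituted alkene. This moves the whole oxygen pattern and the chain position into a molecule made by carbonyl addition, so no aromatic substitution is needed. The gain is one ring and the complete regiochemistry of ring B. The demand is a 4π opening in which the silyloxy group rotates outward, and a ketene that is not intercepted before it cyclizes.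

19 to 13 and 16. The bond between the carbinol carbon (future C2(B)) and the alkene carbon (future C1(B)) is cut, together with the O–Si bond. This is the convergent union of the C18 chain fragment with the C4 unit. The demand is addition of the alkenyllithium to the carbonyl next to the alkoxy-bearing carbon and not to the vinylogous ester carbonyl, followed by capture of the alkoxide.

16 to 14. The ring C–H of 16 is traced back to a C–O(isopropyl) bond. The semisquarate comes from the symmetrical diester by partial reduction and acid-mediated loss of isopropanol, which must stop after delivery of one hydride.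

13 to 11 to 10. The C–Br bond is cut (Markovnikov addition of HBr to a terminal alkyne), then the C(sp)–C(sp3) bond between C16 and C17 of the chain. The two alkyne carbons become C1 and C6 of ring B. The demands are a regioselective hydrobromination that spares the aryl ethers and a clean SN2 alkylation of acetylide.

10 to 9 to 8 to 7 to 5 and 2. Functional group changes (iodide from alcohol, alcohol from acid, saturation of the alkene) lead to the cut of the C=C bond between the benzylic carbon and the chain. This Wittig disconnection joins the ring A aldehyde to a C15 unit in one step; the alkene geometry is irrelevant.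

5 to 4 to 3, and 2 to 1. Cut are the C–P bond, the C–Br bond (back to the lactone C–O bond) and the O–Si bond. All fifteen chain carbons come from one cheap macrolactone, and the ring A hydroxyl is masked by a group that survives ylide, hydride, organolithium and heat.

## Other disconnections considered

Alternative 1: The cut is the C1'–C2' bond of the chain next to ring A, made after the diaryl ether is in place. In the forward sense the 23-membered sulfone A2 (ring A–CH2–SO2–(CH2)15–ring B) would be α-halogenated and contracted by Ramberg–Bäcklund loss of SO2 to the styrene-type macrocycle A1. Hydrogenation and threefold demethylation would follow.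
- In favour: the large ring would be closed by C–S bond formation between a thiolate and a primary or benzylic halide, one of the most forgiving macrocyclizations. The diaryl ether would be made earlier between two small partners, where a hindered phenol is easier to handle. On ring closure this plan is the better of the two.
- Against: ring B, with chain, aryloxy and methoxy groups contiguous, would have to be assembled by substitution on an existing arene, which is the regiochemical problem that the chosen plan avoids. The electron-rich rings would have to survive sulfide oxidation and the basic halogenating medium. Three operations (oxidation, contraction, hydrogenation) add no skeletal carbon.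
- Comparison: on structure the chosen plan is stronger for ring B and this alternative for the macrocycle. On mechanism the two are equal, since both ring-forming events are made irreversible (SO2 loss here, aromatization in step 12). On step economy A1 is two steps from the target against five after 22, but more steps would be needed before the key step, so the totals should be of the same order.

Alternative 2: The cuts are C1(B)–C6(B) and C4(B)–C5(B), so ring B is annulated last. In the forward sense dimethyl malonate would add to the macrocyclic α-aryloxy enone A4 under NaOMe, and Claisen closure of the acetyl methyl onto a malonate ester would give the cyclohexane-1,3-dione A3. Ester hydrolysis, decarboxylation, dehydrogenation and demethylation would follow.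
- In favour: the ether oxygen would be attached by simple O-alkylation of the ring A phenol, so no aryl–oxygen coupling is needed at all, which is better than step 16. The oxygen pattern of ring B is fixed by construction (C3 and C5 from carbonyl carbons, C2 already bearing the ether), so on regiocontrol this plan is the equal of the chosen one.
- Against: A3 is at the wrong oxidation level. Aromatization of a 4-aryloxycyclohexane-1,3-dione needs a halogen or quinone oxidant that could also attack electron-rich ring A, and intermediates on that path could expel the aryloxy group. The macrocyclic enone A4 needs a ring closure of its own, and the basic medium invites retro-Michael and transesterification equilibria. The two stereocentres of A3 are of no use.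
- Comparison: the chosen plan delivers ring B aromatic and at the right oxidation level in a reagent-free step. This alternative would need three or four steps after its key step, one of them an oxidation on a sensitive substrate. In exchange it avoids the hindered macro-etherification.

Alternative 3: The cuts are three bonds of ring A, which is built together with the macrocycle. In the forward sense irradiation of the diazoketone A6 at high dilution would give a ketene by Wolff rearrangement. Its (2+2) addition to the tethered aryl ethynyl ether, 4π opening and 6π closure would give A5, and only the two methyl ethers of ring B would remain to be cleaved.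
- In favour: it is the most convergent plan. Ring A, its 1,3,5 pattern (set by the polarization of the ynol ether) and the 22-membered ring would arise in one operation, and a single step would follow, so it is better than the chosen plan in step economy after the key step. It belongs to the same mechanistic family as step 12 (ketene, 4π opening, 6π closure), so the two are equal in being pericyclic cascades without reagents.
- Against: the first bond-forming event requires a short-lived ketene to find an alkyne at the far end of a sixteen-carbon tether. The effective molarity would be low, and dimerization or capture of the ketene would compete. This macrocyclic variant would have to be treated as untested. The aryl ethynyl ether on a hindered phenol oxygen is a labile function, and ring B would still have to be made by aromatic substitution.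
- Comparison: in the chosen plan every reacting atom sits on one four-membered ring and its substituent, so the cascade does not depend on ring size, and the macrocycle is closed separately by a reaction with a fallback. The alternative stakes both ring formations on one step.

Key step: step 12

Remarks on the chemistry:
- Ring B is numbered C1 (chain), C2 (aryloxy), C3 and C5 (oxygens). Ring A is numbered C1 (chain), C3 (ether oxygen), C5 (hydroxyl).
- Atom count: the octadec-1-en-2-yl unit of 19 supplies C1(B), C6(B) and the sixteen methylene groups. Compound 1 supplies the benzylic carbon, 3 supplies fifteen chain carbons, and acetylide supplies the last two.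
- Design of the precursor: the carbinol oxygen of the cyclobutenone is silylated in the flask (18 to 19). The ring expansion then gives ring B with O–C2 masked and O–C5 free, so the methylation of O–C5 needs no choice between two hydroxyls and no air-sensitive free hydroquinone is handled. The skeleton of the precursor and the bond formed are unchanged.
- Compounds 15, 18 and 19 are racemic and drawn as one enantiomer. Compound 7 is expected as a Z-rich mixture and drawn Z; both isomers serve, since step 5 saturates the alkene.

## Route

Step 1
Reactants: 1 3-hydroxy-5-methoxybenzaldehyde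
Product: 2 3-methoxy-5-(triisopropylsilyloxy)benzaldehyde
Conditions: TIPSCl, imidazole, DMF, rt
Reagents that add atoms: chlorotriisopropylsilane, CC(C)[Si](Cl)(C(C)C)C(C)C
Why: Imidazole-promoted O-silylation of a phenol; the bulky triisopropylsilyl ether is chosen because it should withstand the ylide, hydride, acetylide, organolithium and thermal steps and is later removed by fluoride.

Step 2
Reactants: 3 ω-pentadecalactone (oxacyclohexadecan-2-one)
Product: 4 15-bromopentadecanoic acid
Conditions: HBr (33% in AcOH), H2SO4 (cat.), 80 °C
Reagents that add atoms: hydrogen bromide, Br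
Why: Acid-mediated alkyl–oxygen cleavage of the protonated lactone by bromide (SN2 at the O–CH2 carbon), a standard opening of lactones to ω-bromo acids.

Step 3
Reactants: 4 15-bromopentadecanoic acid
Product: 5 (14-carboxytetradecyl)triphenylphosphonium bromide
Conditions: PPh3, MeCN, reflux
Reagents that add atoms: triphenylphosphine, c1ccc(cc1)P(c1ccccc1)c1ccccc1
Why: SN2 quaternization of the phosphine by a primary bromide; the free acid is tolerated, as in the usual ω-carboxyalkyl Wittig salts.

Step 4
Reactants: 5 (14-carboxytetradecyl)triphenylphosphonium bromide; 2 3-methoxy-5-(triisopropylsilyloxy)benzaldehyde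
Product: 7 (Z)-16-[3-methoxy-5-(triisopropylsilyloxy)phenyl]hexadec-15-enoic acid, via ylide carboxylate 6 (not isolated)
Conditions: NaN(SiMe3)2 (2.2 equiv), THF, 0 °C; then 2, −78 °C → rt; dilute HCl work-up
Reagents that add atoms: none
Why: Wittig olefination with a carboxylate-bearing non-stabilized ylide (two equivalents of base deprotonate the acid and the phosphonium salt); it joins the benzylic carbon to the C15 unit, and the Z/E ratio is immaterial because the alkene is reduced next.

Step 5
Reactants: 7 (Z)-16-[3-methoxy-5-(triisopropylsilyloxy)phenyl]hexadec-15-enoic acid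
Product: 8 16-[3-methoxy-5-(triisopropylsilyloxy)phenyl]hexadecanoic acid
Conditions: H2 (1 atm), 10% Pd/C, EtOAc, rt
Reagents that add atoms: none
Why: Heterogeneous hydrogenation of a styrene-type alkene; aryl silyl ether, aryl methyl ether and carboxylic acid are inert, and no benzylic C–O bond is present.

Step 6
Reactants: 8 16-[3-methoxy-5-(triisopropylsilyloxy)phenyl]hexadecanoic acid
Product: 9 16-[3-methoxy-5-(triisopropylsilyloxy)phenyl]hexadecan-1-ol
Conditions: BH3·THF, THF, 0 °C → rt; MeOH, then H2O
Reagents that add atoms: none
Why: Chemoselective borane reduction of a carboxylic acid through its acyloxyborane; the electrophilic hydride does not attack aryl silyl ethers, which a nucleophilic aluminium hydride might.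

Step 7
Reactants: 9 16-[3-methoxy-5-(triisopropylsilyloxy)phenyl]hexadecan-1-ol
Product: 10 [3-(16-iodohexadecyl)-5-methoxyphenoxy]triisopropylsilane
Conditions: I2, PPh3, imidazole, CH2Cl2, 0 °C → rt
Reagents that add atoms: iodine, II
Why: Appel-type iodination: the alkoxyphosphonium ion is displaced by iodide at the primary carbon under nearly neutral conditions.

Step 8
Reactants: 10 [3-(16-iodohexadecyl)-5-methoxyphenoxy]triisopropylsilane
Product: 11 triisopropyl[3-methoxy-5-(octadec-17-yn-1-yl)phenoxy]silane
Conditions: LiC≡CH·H2NCH2CH2NH2, DMSO/THF, 10 °C → rt
Reagents that add atoms: lithium acetylide–ethylenediamine complex, [Li]C#C.NCCN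
Why: SN2 alkylation of acetylide by a primary iodide, the standard two-carbon extension to a terminal alkyne; the hindered silicon of the aryl silyl ether should resist the carbon nucleophile and the amine under dry conditions.

Step 9
Reactants: 11 triisopropyl[3-methoxy-5-(octadec-17-yn-1-yl)phenoxy]silane
Product: 13 [3-(17-bromooctadec-17-en-1-yl)-5-methoxyphenoxy]triisopropylsilane, via bromoalkenylborane 12 (not isolated)
Conditions: B-Br-9-BBN, CH2Cl2, 0 °C; then AcOH, 0 °C → rt
Reagents that add atoms: B-bromo-9-borabicyclo[3.3.1]nonane, BrB1C2CCCC1CCC2
Why: Syn bromoboration of the terminal alkyne puts boron on the terminal carbon and bromine on the internal one; protonolysis of the C–B bond by acetic acid then gives the 2-bromo-1-alkene (net Markovnikov hydrobromination), and at 0 °C addition to the alkyne should be much faster than ether cleavage by the haloborane.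

Step 10
Reactants: 14 diisopropyl squarate (3,4-diisopropoxycyclobut-3-ene-1,2-dione)
Product: 16 3-isopropoxycyclobut-3-ene-1,2-dione (isopropyl semisquarate), via hydroxycyclobutenone 15 (not isolated)
Conditions: LiAlH(OtBu)3, THF, −78 → −20 °C; then conc. HCl, CH2Cl2, rt
Reagents that add atoms: water (its oxygen becomes the new carbonyl oxygen), O
Why: The hindered hydride reduces one carbonyl only, giving 15; acid ionizes the carbinol, water adds to the resulting alkoxy-stabilized cation and isopropanol is lost, which is the established route from squaric esters to semisquarates.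

Step 11
Reactants: 13 [3-(17-bromooctadec-17-en-1-yl)-5-methoxyphenoxy]triisopropylsilane; 16 3-isopropoxycyclobut-3-ene-1,2-dione
Product: 19 rac-4-[tert-butyl(dimethyl)silyloxy]-3-isopropoxy-4-{18-[3-methoxy-5-(triisopropylsilyloxy)phenyl]octadec-1-en-2-yl}cyclobut-2-en-1-one, via alkenyllithium 17 (not isolated), via lithium alkoxide 18 (not isolated)
Conditions: t-BuLi (2.0 equiv), THF/Et2O, −78 °C; 16 (1.3 equiv), THF, −78 °C; then TBSOTf, −78 → −30 °C
Reagents that add atoms: tert-butyldimethylsilyl trifluoromethanesulfonate, CC(C)(C)[Si](C)(C)OS(=O)(=O)C(F)(F)F
Why: Lithium–bromine exchange at −78 °C gives the 2-lithio-1-alkene without touching the aryl ethers, and 1,2-addition goes to the ketone-like carbonyl next to the alkoxy-bearing carbon, not to the deactivated vinylogous ester carbonyl, which fixes isopropoxy at the future C3(B). Capture of alkoxide 18 by the silyl triflate masks the future O–C2; the new carbinol centre is formed as a racemate and is destroyed in step 12.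

Step 12
Reactants: 19 rac-4-[tert-butyl(dimethyl)silyloxy]-3-isopropoxy-4-{18-[3-methoxy-5-(triisopropylsilyloxy)phenyl]octadec-1-en-2-yl}cyclobut-2-en-1-one
Product: 22 4-[tert-butyl(dimethyl)silyloxy]-3-isopropoxy-5-{16-[3-methoxy-5-(triisopropylsilyloxy)phenyl]hexadecyl}phenol, via dienylketene 20 (not isolated), via cyclohexadienone 21 (not isolated)
Conditions: PhMe (degassed, 0.01 M), 110 °C
Reagents that add atoms: none
Why: Heating opens the C1–C4 bond of the cyclobutenone in a conrotatory 4π electrocyclic process to give dienylketene 20. The silyloxy donor on C4 rotates outward, which turns the alkenyl group inward, cis to the ketene. A disrotatory 6π electrocyclization then joins the ketene carbon (future C5 of ring B) to the methylene terminus (future C6) and closes the six-membered carbocycle as dienone 21, and enolization driven by aromatization gives phenol 22. The closest known reaction type is the Moore-type thermal ring expansion of 4-alkenyl-4-hydroxy-, 4-alkoxy- or 4-silyloxycyclobutenones to hydroquinones and their mono-ethers. No stereocentre is formed and the carbinol centre of 19 is destroyed, so the racemic nature of 19 is of no consequence. The step needs torquoselectivity and a ketene that is not intercepted: the donor on C4 secures the first, and the absence of a free hydroxyl (no butenolide pathway), high dilution and an inert solvent secure the second. The oxygen pattern is inherited without any choice: the silylated carbinol oxygen becomes O–C2, the isopropoxy carbon becomes C3, the ketene oxygen becomes the free hydroxyl on C5, and the chain ends on C1.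

Step 13
Reactants: 22 4-[tert-butyl(dimethyl)silyloxy]-3-isopropoxy-5-{16-[3-methoxy-5-(triisopropylsilyloxy)phenyl]hexadecyl}phenol
Product: 23 tert-butyl(2-isopropoxy-4-methoxy-6-{16-[3-methoxy-5-(triisopropylsilyloxy)phenyl]hexadecyl}phenoxy)dimethylsilane
Conditions: MeI, K2CO3, acetone, 45 °C
Reagents that add atoms: iodomethane, CI
Why: Williamson methylation of the only free hydroxyl (O–C5, flanked by two hydrogens); because O–C2 is silylated no site selectivity is needed, and carbonate in dry acetone should leave both aryl silyl ethers intact.

Step 14
Reactants: 23 tert-butyl(2-isopropoxy-4-methoxy-6-{16-[3-methoxy-5-(triisopropylsilyloxy)phenyl]hexadecyl}phenoxy)dimethylsilane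
Product: 24 2-[16-(3-hydroxy-5-methoxyphenyl)hexadecyl]-6-isopropoxy-4-methoxyphenol
Conditions: Bu4NF (2.5 equiv), AcOH (2.5 equiv), THF, 0 °C → rt, under argon
Reagents that add atoms: none
Why: Fluoride cleaves both aryl silyl ethers, driven by the Si–F bond and the good phenoxide leaving groups; the acetic acid buffer keeps the electron-rich ring B phenol protonated and so protects it from air oxidation.

Step 15
Reactants: 24 2-[16-(3-hydroxy-5-methoxyphenyl)hexadecyl]-6-isopropoxy-4-methoxyphenol
Product: 25 3-[16-(2-hydroxy-3-isopropoxy-5-methoxyphenyl)hexadecyl]-5-methoxyphenyl trifluoromethanesulfonate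
Conditions: PhNTf2 (1.05 equiv), Et3N, CH2Cl2, 0 °C → rt
Reagents that add atoms: N-phenylbis(trifluoromethanesulfonimide), O=S(=O)(N(c1ccccc1)S(=O)(=O)C(F)(F)F)C(F)(F)F
Why: O-sulfonylation of a phenol by a bulky, mild triflating agent; the ring A phenol is unhindered and the more acidic, while the C2(B) phenol is flanked by isopropoxy and the chain and should react much more slowly with one equivalent of reagent.

Step 16
Reactants: 25 3-[16-(2-hydroxy-3-isopropoxy-5-methoxyphenyl)hexadecyl]-5-methoxyphenyl trifluoromethanesulfonate
Product: 26 Grevirobstol B 5(A)-O-methyl, 5(B)-O-methyl, 3(B)-O-isopropyl ether (the 22-membered diaryl ether)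
Conditions: Pd(OAc)2 (10 mol %), tBuXPhos (20 mol %), K3PO4, PhMe, 100 °C, slow addition of 25 to a final 1 mM
Reagents that add atoms: none
Why: Buchwald–Hartwig-type diaryl ether coupling: zerovalent palladium formed in the flask inserts into the aryl–OTf bond, the potassium phenoxide replaces triflate on divalent palladium, and the bulky di-tert-butyl biarylphosphine promotes C–O reductive elimination, which ortho substituents on the phenoxide also favour. High dilution and slow addition favour the 22-membered ring over oligomers, and the weak anhydrous base limits S–O cleavage of the triflate.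

Step 17
Reactants: 26 Grevirobstol B 5(A)-O-methyl, 5(B)-O-methyl, 3(B)-O-isopropyl ether
Product: 27 Grevirobstol B
Conditions: BBr3, CH2Cl2, −78 °C → rt; then H2O
Reagents that add atoms: none
Why: Lewis-acid dealkylation of aryl alkyl ethers: boron binds the ether oxygen and bromide removes the methyl and isopropyl groups; the diaryl ether has no alkyl carbon for bromide to attack and survives, and hydrolysis of the aryl borates releases the three phenols.

## Compound list

1 | 3-hydroxy-5-methoxybenzaldehyde | COc1cc(O)cc(C=O)c1 | starting material
2 | 3-methoxy-5-(triisopropylsilyloxy)benzaldehyde | COc1cc(O[Si](C(C)C)(C(C)C)C(C)C)cc(C=O)c1 | intermediate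
3 | ω-pentadecalactone (oxacyclohexadecan-2-one) | O=C1CCCCCCCCCCCCCCO1 | starting material
4 | 15-bromopentadecanoic acid | OC(=O)CCCCCCCCCCCCCCBr | intermediate
5 | (14-carboxytetradecyl)triphenylphosphonium bromide | OC(=O)CCCCCCCCCCCCCC[P+](c1ccccc1)(c1ccccc1)c1ccccc1.[Br-] | intermediate
6 | sodium 15-(triphenylphosphoranylidene)pentadecanoate (ylide carboxylate) | [Na+].[O-]C(=O)CCCCCCCCCCCCCC=P(c1ccccc1)(c1ccccc1)c1ccccc1 | intermediate (not isolated)
7 | (Z)-16-[3-methoxy-5-(triisopropylsilyloxy)phenyl]hexadec-15-enoic acid | OC(=O)CCCCCCCCCCCCC/C=C\c1cc(OC)cc(O[Si](C(C)C)(C(C)C)C(C)C)c1 | intermediate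
8 | 16-[3-methoxy-5-(triisopropylsilyloxy)phenyl]hexadecanoic acid | OC(=O)CCCCCCCCCCCCCCCc1cc(OC)cc(O[Si](C(C)C)(C(C)C)C(C)C)c1 | intermediate
9 | 16-[3-methoxy-5-(triisopropylsilyloxy)phenyl]hexadecan-1-ol | OCCCCCCCCCCCCCCCCc1cc(OC)cc(O[Si](C(C)C)(C(C)C)C(C)C)c1 | intermediate
10 | [3-(16-iodohexadecyl)-5-methoxyphenoxy]triisopropylsilane | ICCCCCCCCCCCCCCCCc1cc(OC)cc(O[Si](C(C)C)(C(C)C)C(C)C)c1 | intermediate
11 | triisopropyl[3-methoxy-5-(octadec-17-yn-1-yl)phenoxy]silane | C#CCCCCCCCCCCCCCCCCc1cc(OC)cc(O[Si](C(C)C)(C(C)C)C(C)C)c1 | intermediate
12 | (Z)-9-{2-bromo-18-[3-methoxy-5-(triisopropylsilyloxy)phenyl]octadec-1-en-1-yl}-9-borabicyclo[3.3.1]nonane | Br/C(CCCCCCCCCCCCCCCCc1cc(OC)cc(O[Si](C(C)C)(C(C)C)C(C)C)c1)=C\B1C2CCCC1CCC2 | intermediate (not isolated)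
13 | [3-(17-bromooctadec-17-en-1-yl)-5-methoxyphenoxy]triisopropylsilane | C=C(Br)CCCCCCCCCCCCCCCCc1cc(OC)cc(O[Si](C(C)C)(C(C)C)C(C)C)c1 | intermediate
14 | diisopropyl squarate (3,4-diisopropoxycyclobut-3-ene-1,2-dione) | CC(C)OC1=C(OC(C)C)C(=O)C1=O | starting material
15 | rac-4-hydroxy-2,3-diisopropoxycyclobut-2-en-1-one (one enantiomer drawn) | CC(C)OC1=C(OC(C)C)[C@H](O)C1=O | intermediate (not isolated)
16 | 3-isopropoxycyclobut-3-ene-1,2-dione | O=C1C=C(OC(C)C)C1=O | intermediate
17 | {18-[3-methoxy-5-(triisopropylsilyloxy)phenyl]octadec-1-en-2-yl}lithium | [Li]C(=C)CCCCCCCCCCCCCCCCc1cc(OC)cc(O[Si](C(C)C)(C(C)C)C(C)C)c1 | intermediate (not isolated)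
18 | lithium alkoxide of rac-4-hydroxy-3-isopropoxy-4-{18-[3-methoxy-5-(triisopropylsilyloxy)phenyl]octadec-1-en-2-yl}cyclobut-2-en-1-one (one enantiomer drawn) | O=C1C=C(OC(C)C)[C@@]1([O-])C(=C)CCCCCCCCCCCCCCCCc1cc(OC)cc(O[Si](C(C)C)(C(C)C)C(C)C)c1.[Li+] | intermediate (not isolated)
19 | rac-4-[tert-butyl(dimethyl)silyloxy]-3-isopropoxy-4-{18-[3-methoxy-5-(triisopropylsilyloxy)phenyl]octadec-1-en-2-yl}cyclobut-2-en-1-one (one enantiomer drawn) | O=C1C=C(OC(C)C)[C@@]1(O[Si](C)(C)C(C)(C)C)C(=C)CCCCCCCCCCCCCCCCc1cc(OC)cc(O[Si](C(C)C)(C(C)C)C(C)C)c1 | intermediate
20 | (Z)-4-[tert-butyl(dimethyl)silyloxy]-3-isopropoxy-21-[3-methoxy-5-(triisopropylsilyloxy)phenyl]-5-methylidenehenicosa-1,3-dien-1-one (dienylketene) | O=C=C/C(OC(C)C)=C(/O[Si](C)(C)C(C)(C)C)C(=C)CCCCCCCCCCCCCCCCc1cc(OC)cc(O[Si](C(C)C)(C(C)C)C(C)C)c1 | intermediate (not isolated)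
21 | 4-[tert-butyl(dimethyl)silyloxy]-3-isopropoxy-5-{16-[3-methoxy-5-(triisopropylsilyloxy)phenyl]hexadecyl}cyclohexa-2,4-dien-1-one | O=C1C=C(OC(C)C)C(O[Si](C)(C)C(C)(C)C)=C(CCCCCCCCCCCCCCCCc2cc(OC)cc(O[Si](C(C)C)(C(C)C)C(C)C)c2)C1 | intermediate (not isolated)
22 | 4-[tert-butyl(dimethyl)silyloxy]-3-isopropoxy-5-{16-[3-methoxy-5-(triisopropylsilyloxy)phenyl]hexadecyl}phenol | CC(C)Oc1cc(O)cc(CCCCCCCCCCCCCCCCc2cc(OC)cc(O[Si](C(C)C)(C(C)C)C(C)C)c2)c1O[Si](C)(C)C(C)(C)C | intermediate
23 | tert-butyl(2-isopropoxy-4-methoxy-6-{16-[3-methoxy-5-(triisopropylsilyloxy)phenyl]hexadecyl}phenoxy)dimethylsilane | CC(C)Oc1cc(OC)cc(CCCCCCCCCCCCCCCCc2cc(OC)cc(O[Si](C(C)C)(C(C)C)C(C)C)c2)c1O[Si](C)(C)C(C)(C)C | intermediate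
24 | 2-[16-(3-hydroxy-5-methoxyphenyl)hexadecyl]-6-isopropoxy-4-methoxyphenol | CC(C)Oc1cc(OC)cc(CCCCCCCCCCCCCCCCc2cc(O)cc(OC)c2)c1O | intermediate
25 | 3-[16-(2-hydroxy-3-isopropoxy-5-methoxyphenyl)hexadecyl]-5-methoxyphenyl trifluoromethanesulfonate | CC(C)Oc1cc(OC)cc(CCCCCCCCCCCCCCCCc2cc(OC)cc(OS(=O)(=O)C(F)(F)F)c2)c1O | intermediate
26 | Grevirobstol B 5(A)-O-methyl, 5(B)-O-methyl, 3(B)-O-isopropyl ether | COc1cc2cc(c1)Oc1c(OC(C)C)cc(OC)cc1CCCCCCCCCCCCCCCC2 | intermediate
27 | Grevirobstol B | Oc1cc2cc(c1)Oc1c(O)cc(O)cc1CCCCCCCCCCCCCCCC2 | target

## Step count and least certain steps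

Total step count: 17. Longest linear sequence: 15 steps, from 3 to 27 (steps 2–9 and 11–17).

Step 16 (macrocyclic etherification). This is the least certain step. Intermolecular coupling to oligomers may compete with ring closure, the triflate S–O bond may be cleaved by phosphate or phenoxide (returning the phenol), the triflate may be reduced, or C–O reductive elimination from the hindered, electron-rich palladium aryloxide may be slow. Fallback: the ring is closed by copper-mediated oxidative coupling instead. It sets out from 25, which is borylated with B2(OH)4 under Pd(OAc)2/XPhos and KOAc in EtOH to give {3-[16-(2-hydroxy-3-isopropoxy-5-methoxyphenyl)hexadecyl]-5-methoxyphenyl}boronic acid F1. F1 is cyclized under Chan–Lam–Evans conditions (Cu(OAc)2, pyridine, 4 Å sieves, CH2Cl2, air, high dilution), a coupling known to tolerate di-ortho-substituted phenols and to close macrocyclic diaryl ethers, and the route is rejoined at 26.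

Step 11 (fragment union with capture of the alkoxide). The alkenyllithium may add in the conjugate sense or at the vinylogous ester carbonyl, or silylation of the hindered tertiary alkoxide may be incomplete and lead to ring opening on warming. Fallback: addition and protection are separated. It sets out from 13 and 16: the addition is quenched with aqueous NH4Cl at −78 °C and the free carbinol rac-4-hydroxy-3-isopropoxy-4-{18-[3-methoxy-5-(triisopropylsilyloxy)phenyl]octadec-1-en-2-yl}cyclobut-2-en-1-one F2 is isolated and purified. F2 is then silylated on its own (TBSOTf, 2,6-lutidine, CH2Cl2, −78 °C), and the route is rejoined at 19.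

Step 12 (key step). The silyl ether may open only slowly at 110 °C, so that transfer or loss of the silyl group, or dimerization and adventitious capture of the ketene, compete with the 6π closure. Fallback: the ring expansion is run on the free carbinol and the two hydroxyls are told apart by hindrance. It sets out from 13 and 16 by way of the carbinol F2 described above. Heating F2 in degassed toluene or p-xylene should give 2-isopropoxy-6-{16-[3-methoxy-5-(triisopropylsilyloxy)phenyl]hexadecyl}benzene-1,4-diol F3, handled under argon. One equivalent of MeI with K2CO3 in acetone should methylate the open hydroxyl on C5 in preference to the flanked one on C2 and give 2-isopropoxy-4-methoxy-6-{16-[3-methoxy-5-(triisopropylsilyloxy)phenyl]hexadecyl}phenol F4. Bu4NF then removes the ring A silyl group and the route is rejoined at 24.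

Step 9 (hydrobromination). The haloborane may begin to cleave the aryl methyl or silyl ether, protonolysis of the alkenylborane may be incomplete, or the regiochemistry may leak to 1-bromoalkenes that are hard to separate. Fallback: the alkenyllithium is generated by a Shapiro reaction instead of halogen–lithium exchange. It sets out from 11, which is hydrated in the Markovnikov sense (Ph3PAuCl/AgOTf cat., dioxane/H2O) to 18-[3-methoxy-5-(triisopropylsilyloxy)phenyl]octadecan-2-one F5. Condensation with 2,4,6-triisopropylbenzenesulfonyl hydrazide gives the (E)-2,4,6-triisopropylbenzenesulfonylhydrazone of that ketone F6. Two equivalents of n-BuLi in THF (−78 → 0 °C) deprotonate F6 at the methyl group and expel sulfinate and nitrogen, and the route is rejoined at 17, which is used in step 11 as before.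

## Further compounds

F1 | step 16 | {3-[16-(2-hydroxy-3-isopropoxy-5-methoxyphenyl)hexadecyl]-5-methoxyphenyl}boronic acid | CC(C)Oc1cc(OC)cc(CCCCCCCCCCCCCCCCc2cc(OC)cc(B(O)O)c2)c1O
F2 | step 11 | rac-4-hydroxy-3-isopropoxy-4-{18-[3-methoxy-5-(triisopropylsilyloxy)phenyl]octadec-1-en-2-yl}cyclobut-2-en-1-one (one enantiomer drawn) | O=C1C=C(OC(C)C)[C@@]1(O)C(=C)CCCCCCCCCCCCCCCCc1cc(OC)cc(O[Si](C(C)C)(C(C)C)C(C)C)c1
F3 | step 12 | 2-isopropoxy-6-{16-[3-methoxy-5-(triisopropylsilyloxy)phenyl]hexadecyl}benzene-1,4-diol | CC(C)Oc1cc(O)cc(CCCCCCCCCCCCCCCCc2cc(OC)cc(O[Si](C(C)C)(C(C)C)C(C)C)c2)c1O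
F4 | step 12 | 2-isopropoxy-4-methoxy-6-{16-[3-methoxy-5-(triisopropylsilyloxy)phenyl]hexadecyl}phenol | CC(C)Oc1cc(OC)cc(CCCCCCCCCCCCCCCCc2cc(OC)cc(O[Si](C(C)C)(C(C)C)C(C)C)c2)c1O
F5 | step 9 | 18-[3-methoxy-5-(triisopropylsilyloxy)phenyl]octadecan-2-one | CC(=O)CCCCCCCCCCCCCCCCc1cc(OC)cc(O[Si](C(C)C)(C(C)C)C(C)C)c1
F6 | step 9 | (E)-N'-{18-[3-methoxy-5-(triisopropylsilyloxy)phenyl]octadecan-2-ylidene}-2,4,6-triisopropylbenzenesulfonohydrazide | C/C(CCCCCCCCCCCCCCCCc1cc(OC)cc(O[Si](C(C)C)(C(C)C)C(C)C)c1)=N\NS(=O)(=O)c1c(C(C)C)cc(C(C)C)cc1C(C)C
A1 | alternative 1 | (E)-1',2'-didehydro Grevirobstol B trimethyl ether | COc1cc(OC)c2c(c1)CCCCCCCCCCCCCC/C=C/c1cc(OC)cc(c1)O2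
A2 | alternative 1 | 23-membered macrocyclic sulfone, ring A–CH2–SO2–(CH2)15–ring B with the diaryl ether in place, trimethyl ether | COc1cc(OC)c2c(c1)CCCCCCCCCCCCCCCS(=O)(=O)Cc1cc(OC)cc(c1)O2
A3 | alternative 2 | macrocycle-fused racemic trans-4-aryloxy-5-alkylcyclohexane-1,3-dione 6-carboxylate, enol form (one enantiomer drawn) | COc1cc2cc(c1)O[C@@H]1C(=O)CC(O)=C(C(=O)OC)[C@H]1CCCCCCCCCCCCCCCC2
A4 | alternative 2 | macrocyclic (Z)-α-aryloxy enone (3-aryloxyalk-3-en-2-one closed through ring A) | COc1cc2cc(c1)O/C(C(C)=O)=C\CCCCCCCCCCCCCCCC2
A5 | alternative 3 | Grevirobstol B ring B dimethyl ether | Oc1cc2cc(c1)Oc1c(OC)cc(OC)cc1CCCCCCCCCCCCCCCC2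
A6 | alternative 3 | 1-diazo-19-(2-ethynyloxy-3,5-dimethoxyphenyl)-3-methylidenenonadecan-2-one | [N-]=[N+]=CC(=O)C(=C)CCCCCCCCCCCCCCCCc1cc(OC)cc(OC)c1OC#C
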